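The flavone is cut along the C4a–C8a edge of ring A. There C8a (O1), C4a (carbonyl C4), C5 and C6 (both OMe) form an unbroken row of four substituted carbons that ordinary phenol acylation cannot deliver. That edge becomes the triple bond of 3,4-dimethoxybenzyne, polarised by the methoxy group at the future C5. In one fluoride-triggered operation the aryne inserts into the acyl–oxygen bond of an arylpropiolate (O1–C8a, C4–C4a). The released phenoxide then closes pyranone ring C (O1–C2), which ends at the target. The precursors are an ortho-silylaryl triflate, reached in three steps from 3,4-dimethoxyphenol by carbamate-directed lithiation, and 3-(3,4,5-trimethoxyphenyl)propiolic acid, reached by carboxylating the aryl alkyne.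

Key step: step 5

Remark: the target has no stereocentre, axis or plane of chirality, so it is one achiral compound and no step has to control configuration.
Remark: the ring carbons of silyl triflate 8 map onto the flavone as C1 (OTf) → C8a, C2 (SiMe3) → C4a, C3 (OMe) → C5, C4 (OMe) → C6.

Step 1
Reactants: 1 3,4-dimethoxyphenol
Product: 2 3,4-dimethoxyphenyl N-isopropylcarbamate
Conditions: i-PrNCO (1.5 equiv), Et3N (cat), CH2Cl2, rt
Reagents that add atoms: isopropyl isocyanate, CC(C)N=C=O
Why: Amine-catalysed addition of the phenol O–H to the isocyanate (O-carbamoylation) is clean and free of by-products, and the secondary carbamate is preferred to an N,N-dialkyl one because its N–H later allows a mild E1cB cleavage that the aryl–silicon bond should survive.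

Step 2
Reactants: 2 3,4-dimethoxyphenyl N-isopropylcarbamate
Product: 6 3,4-dimethoxy-2-(trimethylsilyl)phenyl N-isopropylcarbamate, via N-TBS carbamate 3 (not isolated), via C2-aryllithium 4 (not isolated), via N-TBS C2-TMS carbamate 5 (not isolated)
Conditions: TBSOTf, TMEDA, Et2O, 0 °C to rt; n-BuLi, TMEDA, −78 °C; TMSCl, −78 °C to rt; aq NaHSO4
Reagents that add atoms: chlorotrimethylsilane, C[Si](C)(C)Cl; tert-butyldimethylsilyl triflate, CC(C)(C)[Si](C)(C)OS(=O)(=O)C(F)(F)F (silyl group carried only by 3–5); n-butyllithium, [Li]CCCC (lithium carried only by 4)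
Why: Directed ortho-metalation: once the acidic N–H is masked in situ as the N-silyl carbamate, n-BuLi/TMEDA removes the C2 proton, the only one flanked by both the carbamate and a methoxy oxygen (cooperative 1,3-directing effect), the anion is held at −78 °C to suppress the anionic ortho-Fries shift until TMSCl traps it, and the acidic work-up hydrolyses only the labile N–Si bond.

Step 3
Reactants: 6 3,4-dimethoxy-2-(trimethylsilyl)phenyl N-isopropylcarbamate
Product: 8 3,4-dimethoxy-2-(trimethylsilyl)phenyl trifluoromethanesulfonate, via silylphenol 7 (not isolated)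
Conditions: DBU, Et2NH, MeCN, 40 °C; then PhNTf2, rt
Reagents that add atoms: N-phenylbis(trifluoromethanesulfonimide), O=S(=O)(N(c1ccccc1)S(=O)(=O)C(F)(F)F)C(F)(F)F
Why: DBU deprotonates the carbamate N–H and the anion expels the phenoxide (E1cB), Et2NH scavenges the isopropyl isocyanate as a urea so that the cleavage cannot reverse, and PhNTf2 then O-triflates the phenoxide in the same pot, so the sensitive silylphenol is never worked up.

Step 4
Reactants: 9 5-ethynyl-1,2,3-trimethoxybenzene
Product: 12 3-(3,4,5-trimethoxyphenyl)propiolic acid, via lithium acetylide 10 (not isolated), via lithium propiolate 11 (not isolated)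
Conditions: n-BuLi, THF, −78 °C; CO2, −78 °C to rt; 1 M HCl, 0 °C
Reagents that add atoms: carbon dioxide, O=C=O; n-butyllithium, [Li]CCCC (lithium carried only by 10 and 11)
Why: Deprotonation of the terminal alkyne and carboxylation of the lithium acetylide with CO2 is a standard one-carbon homologation to which the aryl methyl ethers are inert, and cold acidification with evaporation without heating guards against decarboxylation.

Step 5
Reactants: 8 3,4-dimethoxy-2-(trimethylsilyl)phenyl trifluoromethanesulfonate; 12 3-(3,4,5-trimethoxyphenyl)propiolic acid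
Product: 16 Cerosilin B (5,6-dimethoxy-2-(3,4,5-trimethoxyphenyl)-4H-chromen-4-one), via caesium propiolate 13 (not isolated), via 3,4-dimethoxybenzyne 14 (not isolated), via hydroxyaryl ynone 15 (not isolated)
Conditions: 8 (1.5 equiv), CsF (4 equiv), dry THF (0.02 M), sealed tube, 125 °C
Reagents that add atoms: caesium fluoride, [Cs+].[F-] (caesium carried only by 13 and by the phenoxide form of 15)
Why: Fluoride attacks silicon of 8 and triflate departs, which releases aryne 14 slowly because CsF is barely soluble in THF, while the same salt converts 12 into carboxylate 13 and stores the proton as bifluoride. The methoxy group on the carbon next to the triple bond (future C5) distorts 14 so that the remote terminus is the flatter, more electrophilic one; a carboxylate oxygen of 13 therefore bonds there (O1–C8a) and the charge lands on C4a, beside the σ-withdrawing C–OMe bond. The carbanion attacks its own ester carbonyl (4-exo-trig) and the strained tetrahedral adduct reopens by breaking the old acyl–oxygen bond, which sets C4–C4a and frees the phenoxide of 15; this is the known intermolecular C–O insertion of arynes into carboxylic acids, a relative of the anionic ortho-Fries rearrangement. The single new ring, the pyran-4-one, closes by 6-endo-dig oxa-Michael addition of that phenoxide to the aryl-bearing alkyne carbon (O1–C2), and the allenolate so formed takes up the stored proton at C3. Two selectivities are needed: the orientation of insertion, secured by the methoxy-induced aryne distortion, and 6-endo over 5-exo closure (flavone, not aurone), secured by the aprotic medium, in which only attack at the β-carbon gives a carbonyl-stabilised anion. No stereocentre is created, and high dilution together with the high temperature should favour the intramolecular acyl shift over bimolecular proton transfer to the aryl anion.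

Compound list
1 | 3,4-dimethoxyphenol | COc1ccc(O)cc1OC | starting material
2 | 3,4-dimethoxyphenyl N-isopropylcarbamate | COc1ccc(OC(=O)NC(C)C)cc1OC | intermediate
3 | 3,4-dimethoxyphenyl N-(tert-butyldimethylsilyl)-N-isopropylcarbamate | COc1ccc(OC(=O)N(C(C)C)[Si](C)(C)C(C)(C)C)cc1OC | intermediate
4 | {6-[N-(tert-butyldimethylsilyl)-N-isopropylcarbamoyloxy]-2,3-dimethoxyphenyl}lithium | COc1ccc(OC(=O)N(C(C)C)[Si](C)(C)C(C)(C)C)c([Li])c1OC | intermediate
5 | 3,4-dimethoxy-2-(trimethylsilyl)phenyl N-(tert-butyldimethylsilyl)-N-isopropylcarbamate | COc1ccc(OC(=O)N(C(C)C)[Si](C)(C)C(C)(C)C)c([Si](C)(C)C)c1OC | intermediate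
6 | 3,4-dimethoxy-2-(trimethylsilyl)phenyl N-isopropylcarbamate | COc1ccc(OC(=O)NC(C)C)c([Si](C)(C)C)c1OC | intermediate
7 | 3,4-dimethoxy-2-(trimethylsilyl)phenol | COc1ccc(O)c([Si](C)(C)C)c1OC | intermediate
8 | 3,4-dimethoxy-2-(trimethylsilyl)phenyl trifluoromethanesulfonate | COc1ccc(OS(=O)(=O)C(F)(F)F)c([Si](C)(C)C)c1OC | intermediate
9 | 5-ethynyl-1,2,3-trimethoxybenzene | C#Cc1cc(OC)c(OC)c(OC)c1 | starting material
10 | lithium (3,4,5-trimethoxyphenyl)acetylide | [Li]C#Cc1cc(OC)c(OC)c(OC)c1 | intermediate
11 | lithium 3-(3,4,5-trimethoxyphenyl)propiolate | COc1cc(C#CC(=O)[O-])cc(OC)c1OC.[Li+] | intermediate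
12 | 3-(3,4,5-trimethoxyphenyl)propiolic acid | COc1cc(C#CC(=O)O)cc(OC)c1OC | intermediate
13 | caesium 3-(3,4,5-trimethoxyphenyl)propiolate | COc1cc(C#CC(=O)[O-])cc(OC)c1OC.[Cs+] | intermediate
14 | 3,4-dimethoxybenzyne (1,2-didehydro-3,4-dimethoxybenzene) | COC1=C(OC)C#CC=C1 | intermediate
15 | 1-(6-hydroxy-2,3-dimethoxyphenyl)-3-(3,4,5-trimethoxyphenyl)prop-2-yn-1-one (caesium phenoxide in the flask, drawn as the phenol) | COc1ccc(O)c(C(=O)C#Cc2cc(OC)c(OC)c(OC)c2)c1OC | intermediate
16 | Cerosilin B, 5,6-dimethoxy-2-(3,4,5-trimethoxyphenyl)-4H-chromen-4-one | COc1cc(-c2cc(=O)c3c(OC)c(OC)ccc3o2)cc(OC)c1OC | target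

Total step count: 5. Longest linear sequence: 4 steps (1, 2, 3, 5); step 4 is the one-step side branch.

Steps most likely to fail

**Step 5.** Three things may go wrong:
- The carbanion at C4a may pick up a proton before the acyl group migrates, which amounts to mere O-arylation of the acid.
- The carbanion may add to the alkyne instead of the carbonyl.
- The propiolate may lose CO2 at 125 °C.

The fallback is a palladium-catalysed carbonylative annulation that needs no aryne. It sets out from 2 and 9 and comes back at 15. Carbamate 2 is N-silylated and lithiated to 4 as in step 2. Iodine at −78 °C should then give 2-iodo-3,4-dimethoxyphenyl N-(tert-butyldimethylsilyl)-N-isopropylcarbamate F1, and the bisulfate work-up should give 2-iodo-3,4-dimethoxyphenyl N-isopropylcarbamate F2. DBU and Et2NH in MeCN at 40 °C should release 2-iodo-3,4-dimethoxyphenol F3. Carbonylative Sonogashira coupling of F3 with alkyne 9 (PdCl2(dppf) cat, CO, Et2NH, 120 °C) should give ynone 15. This closes to 16 in the same pot, since a secondary-amine medium favours the six-membered ring.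

**Step 2.** Three things may go wrong:
- N-Silylation may be incomplete, so that the base removes the N–H and the carbamate collapses.
- The carbamoyl group may migrate to carbon (anionic ortho-Fries shift) before the crowded carbanion is silylated.
- Metalation may stray to C6.

The fallback uses a directing group that can neither collapse nor migrate. It sets out from 1 and comes back at 7. MOMCl and i-Pr2NEt in CH2Cl2 should give 1,2-dimethoxy-4-(methoxymethoxy)benzene F4. n-BuLi in THF at 0 °C should metalate the carbon between the acetal and the methoxy group to give [2,3-dimethoxy-6-(methoxymethoxy)phenyl]lithium F5. This anion tolerates 0 °C to rt, which leaves time for TMSCl to give [2,3-dimethoxy-6-(methoxymethoxy)phenyl]trimethylsilane F6. Silica-supported NaHSO4 in CH2Cl2 at rt should remove the phenolic acetal and give 7. This is triflated with DBU and PhNTf2, as in the second half of step 3, to give 8.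

**Step 3.** Two things may go wrong:
- The electron-rich aryl–silicon bond, flanked by two oxygens, may be lost by protodesilylation while the phenoxide sits in the protic amine medium.
- The hindered phenoxide may be sulfonylated too slowly by the mild imide reagent.

In the fallback the carbamate is cleaved before any silicon is on carbon. Silicon then arrives last, by an intramolecular oxygen-to-carbon shift in an aprotic pot that ends with Tf2O. It sets out from 2 and comes back at 8.

Carbamate 2 is taken to 4 as in step 2. 1,2-Dibromotetrachloroethane at −78 °C should give 2-bromo-3,4-dimethoxyphenyl N-(tert-butyldimethylsilyl)-N-isopropylcarbamate F7, and the bisulfate work-up should give 2-bromo-3,4-dimethoxyphenyl N-isopropylcarbamate F8. DBU and Et2NH in MeCN should give 2-bromo-3,4-dimethoxyphenol F9, and HMDS in refluxing THF should give (2-bromo-3,4-dimethoxyphenoxy)trimethylsilane F10.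

n-BuLi in THF at −100 to −78 °C should effect bromine–lithium exchange to [2,3-dimethoxy-6-(trimethylsilyloxy)phenyl]lithium F11. Retro-Brook rearrangement of F11 should give lithium 3,4-dimethoxy-2-(trimethylsilyl)phenoxide F12, and Tf2O added to the cold solution should give 8.

Further compounds
F1 | step 5 | 2-iodo-3,4-dimethoxyphenyl N-(tert-butyldimethylsilyl)-N-isopropylcarbamate | COc1ccc(OC(=O)N(C(C)C)[Si](C)(C)C(C)(C)C)c(I)c1OC
F2 | step 5 | 2-iodo-3,4-dimethoxyphenyl N-isopropylcarbamate | COc1ccc(OC(=O)NC(C)C)c(I)c1OC
F3 | step 5 | 2-iodo-3,4-dimethoxyphenol | COc1ccc(O)c(I)c1OC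
F4 | step 2 | 1,2-dimethoxy-4-(methoxymethoxy)benzene | COCOc1ccc(OC)c(OC)c1
F5 | step 2 | [2,3-dimethoxy-6-(methoxymethoxy)phenyl]lithium | COCOc1ccc(OC)c(OC)c1[Li]
F6 | step 2 | [2,3-dimethoxy-6-(methoxymethoxy)phenyl]trimethylsilane | COCOc1ccc(OC)c(OC)c1[Si](C)(C)C
F7 | step 3 | 2-bromo-3,4-dimethoxyphenyl N-(tert-butyldimethylsilyl)-N-isopropylcarbamate | COc1ccc(OC(=O)N(C(C)C)[Si](C)(C)C(C)(C)C)c(Br)c1OC
F8 | step 3 | 2-bromo-3,4-dimethoxyphenyl N-isopropylcarbamate | COc1ccc(OC(=O)NC(C)C)c(Br)c1OC
F9 | step 3 | 2-bromo-3,4-dimethoxyphenol | COc1ccc(O)c(Br)c1OC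
F10 | step 3 | (2-bromo-3,4-dimethoxyphenoxy)trimethylsilane | COc1ccc(O[Si](C)(C)C)c(Br)c1OC
F11 | step 3 | [2,3-dimethoxy-6-(trimethylsilyloxy)phenyl]lithium | COc1ccc(O[Si](C)(C)C)c([Li])c1OC
F12 | step 3 | lithium 3,4-dimethoxy-2-(trimethylsilyl)phenoxide | COc1ccc([O-])c([Si](C)(C)C)c1OC.[Li+]
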